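**Assumption:** the target has no stereocentres, so "single enantiomer" is read as the single (E)-alkene isomer, (E)-6-(4-hydroxy-3-methylbut-2-enyl)genistein. The route is designed from general precedent and has not been run.

## Retrosynthetic overview

1. No ring is formed: the chromen-4-one and the B-ring are bought intact as genistein, and only the C6 side chain is built.
2. The allylic alcohol comes from an (E)-2-methyl-enal, made by cross-metathesis of a 6-allyl group with methacrolein (this sets the E geometry).
3. The 6-allyl group comes from aromatic Claisen rearrangement of a 5-O-allyl ether, where C6 is the only free ortho position, so regiochemistry is fixed.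
4. The 5-O-allyl ether comes from genistein 7,4'-diacetate; the chelated 5-OH is left free by selective acetylation.

## Route

**Step 1**
Reactants: **1** genistein; **2** acetic anhydride
Product: **3** 7,4'-di-O-acetylgenistein (4-(7-acetoxy-5-hydroxy-4-oxo-4H-chromen-3-yl)phenyl acetate)
Conditions: Ac2O (2.2 equiv), pyridine, 0 °C → rt
Reagents that add atoms: acetic anhydride, CC(=O)OC(C)=O
Why: Chemoselective O-acylation; the 5-OH is hydrogen-bonded to the C4 carbonyl and much less nucleophilic, so limited Ac2O acylates only the 7- and 4'-OH.

**Step 2**
Reactants: **3**; **4** allyl alcohol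
Product: **5** 5-O-allyl-7,4'-di-O-acetylgenistein
Conditions: allyl alcohol (1.5 equiv), PPh3, DIAD, THF, 0 °C → rt
Reagents that add atoms: allyl alcohol, C=CCO
Why: Mitsunobu etherification of the only free phenol; the neutral conditions avoid the acetate cleavage or migration that a base-mediated alkylation would cause.

**Step 3**
Reactants: **5**
Product: **6** 6-allyl-7,4'-di-O-acetylgenistein (6-allyl-5-hydroxy, 7- and 4'-OAc)
Conditions: PhNEt2, 200 °C (sealed tube or microwave), Ar, 1–2 h
Reagents that add atoms: none
Why: Aromatic Claisen [3,3] rearrangement; the only open ortho position to O5 is C6 (C4a is the ring fusion), and the dienone tautomerises at once to the chelated 5-OH phenol, so allyl is delivered to C6 only.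

**Step 4**
Reactants: **6**; **7** methacrolein
Product: **8** (E)-4-[7-acetoxy-3-(4-acetoxyphenyl)-5-hydroxy-4-oxo-4H-chromen-6-yl]-2-methylbut-2-enal
Conditions: methacrolein (10 equiv), Hoveyda–Grubbs II (5–10 mol%), 1,4-benzoquinone (10 mol%), CH2Cl2, 40 °C
Reagents that add atoms: methacrolein, CC(=C)C=O
Why: Olefin cross-metathesis of a terminal alkene with a 1,1-disubstituted enal, losing ethylene; it is under thermodynamic control and gives the (E)-trisubstituted enal (CHO trans to CH2Ar, typically >20:1). Benzoquinone suppresses allyl-to-propenyl isomerisation, and the electron-poor C2=C3 of the chromone is metathesis-inert.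

**Step 5**
Reactants: **8**
Product: **9** target, 5,7-dihydroxy-3-(4-hydroxyphenyl)-6-[(E)-4-hydroxy-3-methylbut-2-en-1-yl]-4H-chromen-4-one
Conditions: NaBH4, MeOH/THF, 0 °C, 20 min; then K2CO3, rt, 1 h; aq. NH4Cl work-up (one pot)
Reagents that add atoms: none (hydride and protons only; both acetyl groups are removed)
Why: 1,2-Reduction of the aldehyde is much faster than attack on the chelated, vinylogous-ester chromone carbonyl, and the aryl acetates are then removed by base methanolysis. Reduction is done before the base treatment so the γ-acidic enal is never exposed to carbonate, and the E-alkene is not touched.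

## Compound list

1 | genistein | O=c1c(-c2ccc(O)cc2)coc2cc(O)cc(O)c12 | starting material
2 | acetic anhydride | CC(=O)OC(C)=O | starting material
3 | 7,4'-di-O-acetylgenistein | CC(=O)Oc1ccc(cc1)-c1coc2cc(OC(C)=O)cc(O)c2c1=O | intermediate
4 | allyl alcohol | C=CCO | starting material
5 | 5-O-allyl-7,4'-di-O-acetylgenistein | CC(=O)Oc1ccc(cc1)-c1coc2cc(OC(C)=O)cc(OCC=C)c2c1=O | intermediate
6 | 6-allyl-7,4'-di-O-acetylgenistein | CC(=O)Oc1ccc(cc1)-c1coc2cc(OC(C)=O)c(CC=C)c(O)c2c1=O | intermediate
7 | methacrolein | CC(=C)C=O | starting material
8 | (E)-enal, 7,4'-diacetate | C/C(C=O)=C\Cc1c(OC(C)=O)cc2occ(-c3ccc(OC(C)=O)cc3)c(=O)c2c1O | intermediate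
9 | (E)-6-(4-hydroxy-3-methylbut-2-enyl)genistein | C/C(=C\Cc1c(O)cc2occ(-c3ccc(O)cc3)c(=O)c2c1O)CO | target

## Summary

Total steps: 5. Longest linear sequence: 5, from genistein.

Steps most likely to fail, each with a fallback:

1. **Step 4 (cross-metathesis).** Risks are allyl-to-propenyl isomerisation, catalyst chelation by the ortho-phenol, and low conversion with the hindered enal. Fallback: cross-metathesise **6** with 2-methyl-2-butene to give the 6-prenyl compound (wighteone diacetate), then introduce the oxygen by E-selective allylic C–H oxidation (SeO2/t-BuOOH), followed by the same NaBH4/K2CO3 finish.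
2. **Step 3 (thermal Claisen).** Risks are acetate scrambling or loss at 200 °C and cyclisation of the ortho-allylphenol to a dihydrofuran. Fallback: skip the O-allyl/Claisen sequence and functionalise C6 directly, by 5-OH-directed 6-iodination of **3** (BnMe3N·ICl2 or NIS) followed by Stille coupling with allyltributylstannane to give **6**.
3. **Step 2 (Mitsunobu on the chelated 5-OH).** The risk is a sluggish reaction and difficult separation from Ph3PO and hydrazide by-products. Fallback: Pd(0)-catalysed Tsuji–Trost O-allylation with allyl methyl carbonate (Pd(PPh3)4, THF), which is neutral and decarboxylative and leaves the acetates intact.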